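**Plan**

- Retrosynthetic cuts: the butenolide C=C and its ester C–O; the side-chain methyl and H across C3′=C4′ (back to an alkyne) and the C4′–C5′ bond (acetylide plus (R)-epichlorohydrin); the pyran bonds C4–C4a and C3–C2 together; the aryl ester.
- Enabling feature: O1 sits between the ring carbons C8a=C4a of the benzene ring and the fully substituted C2. Protonating an aryl enol ether therefore gives C4a=C8a–O1=C2(+), a cationic 2-oxadiene, and C3=C4 is the footprint of a two-carbon dienophile (an enol silane whose OSiMe3 group is eliminated afterwards).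
- Forward order: the benzene ring (ring A) is bought; the pyran ring (ring B) is annulated onto it; the chain is grown from C4′ to C7′; the butenolide (ring C) is closed last by metathesis with a separately made acrylic acid.
- Stereochemistry: C2 (R) from the chiral counter-anion in the annulation; the lactone carbon (R) from (R)-epichlorohydrin; the (E)-alkene from hydroxyl-directed trans-hydrostannation followed by methylation with retention.

Key step: step 4

Assumption: the sense of induction of the chiral acid in step 4 cannot be predicted; the enantiomer that favours the (R)-chromene is meant. Locants follow the chromene (O1, C2, C3, C4, C4a, C5–C8, C8a) and the side chain from C2 (C1′ onward).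

**Route**

Step 1
Reactants: 1 2-methylbenzene-1,4-diol
Product: 2 2-methyl-4-[(triisopropylsilyl)oxy]phenol
Conditions: iPr3SiCl (1.0 equiv), imidazole, DMF, 0 °C → rt
Reagents that add atoms: chlorotriisopropylsilane, CC(C)[Si](Cl)(C(C)C)C(C)C
Why: Silyl ether formation with the bulky chlorosilane should take place at the unhindered 4-OH and leave free the 1-OH next to the methyl group, which becomes O1.

Step 2
Reactants: 2 2-methyl-4-[(triisopropylsilyl)oxy]phenol; 3 5-(trimethylsilyl)pent-4-ynoic acid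
Product: 4 2-methyl-4-[(triisopropylsilyl)oxy]phenyl 5-(trimethylsilyl)pent-4-ynoate
Conditions: DCC, 4-(dimethylamino)pyridine (cat.), CH2Cl2, 0 °C → rt
Reagents that add atoms: none
Why: Steglich esterification should acylate the remaining hindered phenol; the ester carbonyl carbon is the future C2.

Step 3
Reactants: 4 2-methyl-4-[(triisopropylsilyl)oxy]phenyl 5-(trimethylsilyl)pent-4-ynoate
Product: 5 triisopropyl(3-methyl-4-{[6-(trimethylsilyl)hex-1-en-5-yn-2-yl]oxy}phenoxy)silane
Conditions: Tebbe reagent Cp2Ti(μ-Cl)(μ-CH2)AlMe2 (1.2 equiv), pyridine (cat.), THF–toluene, −40 → 0 °C; aq. NaOH quench; basic alumina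
Reagents that add atoms: Tebbe reagent, C[Al-]1(C)C[Ti](C2C=CC=C2)(C2C=CC=C2)[Cl+]1
Why: Tebbe methylenation turns aryl esters into 1,1-disubstituted aryl enol ethers, and the electrophilic aryl ester should react at low temperature before the silyl-capped alkyne; the new CH2 becomes the C2 methyl group.

Step 4
Reactants: 5 triisopropyl(3-methyl-4-{[6-(trimethylsilyl)hex-1-en-5-yn-2-yl]oxy}phenoxy)silane; 6 trimethyl(vinyloxy)silane
Product: 9 {[(2R)-2,8-dimethyl-2-[4-(trimethylsilyl)but-3-yn-1-yl]-2H-chromen-6-yl]oxy}triisopropylsilane, via oxocarbenium ion 7 (not isolated), via 4-silyloxychromane 8 (not isolated)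
Conditions: imidodiphosphorimidate (IDPi) acid [(ArO)2P(=NSO2CF3)]2NH, (ArO)2 = 3,3′-bis[3,5-bis(trifluoromethyl)phenyl]-1,1′-binaphthalene-2,2′-diolate (5 mol %, the enantiomer of the acid that delivers 2R), 6 (4 equiv), 5 Å molecular sieves, toluene, −60 °C, slow addition of 5; then p-toluenesulfonic acid monohydrate (10 mol %), 0 °C → rt, one pot
Reagents that add atoms: none
Why: Proposed new method: the confined chiral acid protonates the CH2 terminus of 5 to give ion pair 7, whose C4a=C8a–O1=C2(+) array is a cationic 2-oxadiene; the CH2 carbon of enol silane 6 adds to C2 (C3–C2 bond) and the O-silyl oxocarbenium carbon so created is attacked by ring carbon C4a (C4–C4a bond), which closes ring B by a 6-exo-trig Friedel–Crafts closure onto the C=O(+) carbon (overall a stepwise inverse-demand [4+2]) and gives 8, from which acid expels Me3SiOH to leave the C3=C4 alkene. The closest known reactions are the oxa-Povarov reaction of aldehyde-derived aryl oxocarbenium ions with alkenes (racemic) and the IDPi-catalysed enantioselective additions of enol silanes to oxocarbenium ions and to small methyl ketones; the ketone-derived aryl oxocarbenium ion and its enantiofacial control are the new elements. The C2 stereocentre is set in the C3–C2 bond formation by the chiral counter-anion, which must tell CH3 from the CH2CH2 chain inside its pocket; the C4 stereocentre of 8 is transient and is erased on elimination. Regioselectivity of ring closure is secured by the C8 methyl group, which blocks the other ortho position of O1; chemoselectivity is secured because 5 holds the only 1,1-disubstituted (most basic) enol ether, because the silyl cap makes attack of the alkyne on either cation unfavourable (an α-silyl vinyl cation or a ring too small), and because excess 6 should outrun head-to-tail self-condensation of 5.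

Step 5
Reactants: 9 {[(2R)-2,8-dimethyl-2-[4-(trimethylsilyl)but-3-yn-1-yl]-2H-chromen-6-yl]oxy}triisopropylsilane; 10 (R)-epichlorohydrin
Product: 11 (2R)-1-chloro-7-{(2R)-2,8-dimethyl-6-[(triisopropylsilyl)oxy]-2H-chromen-2-yl}hept-4-yn-2-ol
Conditions: MeLi·LiBr (1.05 equiv), THF, 0 °C → rt; then BF3·OEt2, 10, −78 °C
Reagents that add atoms: none
Why: MeLi·LiBr cleaves the C(sp)–Si bond to the lithium acetylide, which with BF3 opens the epoxide at its CH2 carbon (SN2 alkynylation of an epoxide), so the C–O stereocentre of 10 is untouched and becomes the (R)-carbinol of the future lactone.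

Step 6
Reactants: 11 (2R)-1-chloro-7-{(2R)-2,8-dimethyl-6-[(triisopropylsilyl)oxy]-2H-chromen-2-yl}hept-4-yn-2-ol
Product: 12 (2R,4Z)-1-chloro-7-{(2R)-2,8-dimethyl-6-[(triisopropylsilyl)oxy]-2H-chromen-2-yl}-4-(tributylstannyl)hept-4-en-2-ol
Conditions: Bu3SnH (1.1 equiv), [Cp*RuCl]4 (cat.), CH2Cl2, rt
Reagents that add atoms: tributyltin hydride, CCCC[SnH](CCCC)CCCC
Why: Ruthenium-catalysed trans-hydrostannation of an internal alkyne, in which the free homopropargylic OH should steer tin to the proximal alkyne carbon and the anti addition places H and Sn trans, fixing the later (E) geometry.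

Step 7
Reactants: 12 (2R,4Z)-1-chloro-7-{(2R)-2,8-dimethyl-6-[(triisopropylsilyl)oxy]-2H-chromen-2-yl}-4-(tributylstannyl)hept-4-en-2-ol
Product: 13 (2R,4E)-1-chloro-7-{(2R)-2,8-dimethyl-6-[(triisopropylsilyl)oxy]-2H-chromen-2-yl}-4-methylhept-4-en-2-ol
Conditions: MeI, copper thiophene-2-carboxylate Cu(O2CC4H3S), [Bu4N][Ph2PO2], Pd(PPh3)4 (cat.), DMF, rt
Reagents that add atoms: iodomethane, CI
Why: Copper-mediated, palladium-assisted methyl-for-tin exchange (Stille-type C-methylation of an alkenylstannane) should proceed with retention of alkene geometry and tolerate the free alcohol and the alkyl chloride.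

Step 8
Reactants: 13 (2R,4E)-1-chloro-7-{(2R)-2,8-dimethyl-6-[(triisopropylsilyl)oxy]-2H-chromen-2-yl}-4-methylhept-4-en-2-ol
Product: 15 (3R,5E)-8-{(2R)-2,8-dimethyl-6-[(triisopropylsilyl)oxy]-2H-chromen-2-yl}-5-methylocta-1,5-dien-3-ol, via epoxide 14 (not isolated)
Conditions: Me3S+ I− (excess), n-BuLi, THF, −10 °C → rt
Reagents that add atoms: trimethylsulfonium iodide, C[S+](C)C.[I-]
Why: Dimethylsulfonium methylide first acts as base to close epoxide 14, then opens it at the CH2 terminus and the betaine loses Me2S (one-carbon homologation of a terminal epoxide to an allylic alcohol); the carbinol stereocentre is not involved.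

Step 9
Reactants: 16 triethyl phosphonoacetate; 17 5-bromo-2-methylpent-2-ene
Product: 18 ethyl 2-(diethoxyphosphoryl)-6-methylhept-5-enoate
Conditions: NaH, DMF, 0 → 60 °C
Reagents that add atoms: none
Why: C-alkylation of the sodium phosphonoacetate with a primary bromide.

Step 10
Reactants: 18 ethyl 2-(diethoxyphosphoryl)-6-methylhept-5-enoate
Product: 19 ethyl 6-methyl-2-methylidenehept-5-enoate
Conditions: 37% aq. HCHO, K2CO3, H2O, 70 °C
Reagents that add atoms: formaldehyde, C=O
Why: Horner–Wadsworth–Emmons methylenation with aqueous formaldehyde gives the 2-substituted acrylate.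

Step 11
Reactants: 19 ethyl 6-methyl-2-methylidenehept-5-enoate
Product: 20 6-methyl-2-methylidenehept-5-enoic acid
Conditions: LiOH, THF–H2O, rt; then aq. HCl
Reagents that add atoms: lithium hydroxide (aqueous), [Li+].[OH-]
Why: Saponification of the ethyl ester.

Step 12
Reactants: 15 (3R,5E)-8-{(2R)-2,8-dimethyl-6-[(triisopropylsilyl)oxy]-2H-chromen-2-yl}-5-methylocta-1,5-dien-3-ol; 20 6-methyl-2-methylidenehept-5-enoic acid
Product: 21 (3R,5E)-8-{(2R)-2,8-dimethyl-6-[(triisopropylsilyl)oxy]-2H-chromen-2-yl}-5-methylocta-1,5-dien-3-yl 6-methyl-2-methylidenehept-5-enoate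
Conditions: DCC, 4-(dimethylamino)pyridine (cat.), CH2Cl2, 0 °C → rt
Reagents that add atoms: none
Why: Steglich esterification of the secondary allylic alcohol, which does not touch either stereocentre.

Step 13
Reactants: 21 (3R,5E)-8-{(2R)-2,8-dimethyl-6-[(triisopropylsilyl)oxy]-2H-chromen-2-yl}-5-methylocta-1,5-dien-3-yl 6-methyl-2-methylidenehept-5-enoate
Product: 22 (5R)-5-[(2E)-5-{(2R)-2,8-dimethyl-6-[(triisopropylsilyl)oxy]-2H-chromen-2-yl}-2-methylpent-2-en-1-yl]-3-(4-methylpent-3-en-1-yl)furan-2(5H)-one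
Conditions: second-generation Grubbs catalyst (H2IMes)(PCy3)Cl2Ru=CHPh (5–10 mol %), CH2Cl2 (dilute), 40 °C
Reagents that add atoms: none
Why: Ring-closing metathesis should start at the monosubstituted vinyl group and close the five-membered ring onto the 1,1-disubstituted acrylate, while the trisubstituted alkenes and the chromene alkene could only form four- or eight-membered rings.

Step 14
Reactants: 22 (5R)-5-[(2E)-5-{(2R)-2,8-dimethyl-6-[(triisopropylsilyl)oxy]-2H-chromen-2-yl}-2-methylpent-2-en-1-yl]-3-(4-methylpent-3-en-1-yl)furan-2(5H)-one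
Product: 23 2'-epi-tuberatolide B, (5R)-5-{(2E)-5-[(2R)-6-hydroxy-2,8-dimethyl-2H-chromen-2-yl]-2-methylpent-2-en-1-yl}-3-(4-methylpent-3-en-1-yl)furan-2(5H)-one
Conditions: Bu4NF, AcOH, THF, 0 °C
Reagents that add atoms: none
Why: Fluoride cleavage of the aryl silyl ether, buffered with acetic acid so that the acidic γ-hydrogen of the butenolide is not removed.

**Compound list**

1 | 2-methylbenzene-1,4-diol (methylhydroquinone) | Cc1cc(O)ccc1O | starting material
2 | 2-methyl-4-[(triisopropylsilyl)oxy]phenol | Cc1cc(O[Si](C(C)C)(C(C)C)C(C)C)ccc1O | intermediate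
3 | 5-(trimethylsilyl)pent-4-ynoic acid | C[Si](C)(C)C#CCCC(=O)O | starting material
4 | 2-methyl-4-[(triisopropylsilyl)oxy]phenyl 5-(trimethylsilyl)pent-4-ynoate | C[Si](C)(C)C#CCCC(=O)Oc1ccc(O[Si](C(C)C)(C(C)C)C(C)C)cc1C | intermediate
5 | triisopropyl(3-methyl-4-{[6-(trimethylsilyl)hex-1-en-5-yn-2-yl]oxy}phenoxy)silane | C=C(CCC#C[Si](C)(C)C)Oc1ccc(O[Si](C(C)C)(C(C)C)C(C)C)cc1C | intermediate
6 | trimethyl(vinyloxy)silane | C=CO[Si](C)(C)C | starting material
7 | O-aryl oxocarbenium ion from 5 (cation of the ion pair with the catalyst anion) | C[Si](C)(C)C#CCCC(C)=[O+]c1ccc(O[Si](C(C)C)(C(C)C)C(C)C)cc1C | intermediate (not isolated)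
8 | (2R)-2,8-dimethyl-6-[(triisopropylsilyl)oxy]-4-[(trimethylsilyl)oxy]-2-[4-(trimethylsilyl)but-3-yn-1-yl]chromane (both C4 epimers) | C[Si](C)(C)C#CCC[C@]1(C)CC(O[Si](C)(C)C)c2cc(O[Si](C(C)C)(C(C)C)C(C)C)cc(C)c2O1 | intermediate (not isolated)
9 | {[(2R)-2,8-dimethyl-2-[4-(trimethylsilyl)but-3-yn-1-yl]-2H-chromen-6-yl]oxy}triisopropylsilane | C[Si](C)(C)C#CCC[C@]1(C)C=Cc2cc(O[Si](C(C)C)(C(C)C)C(C)C)cc(C)c2O1 | intermediate
10 | (R)-epichlorohydrin, (2R)-2-(chloromethyl)oxirane | ClC[C@H]1CO1 | starting material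
11 | (2R)-1-chloro-7-{(2R)-2,8-dimethyl-6-[(triisopropylsilyl)oxy]-2H-chromen-2-yl}hept-4-yn-2-ol | ClC[C@@H](CC#CCC[C@]2(C)C=Cc3cc(O[Si](C(C)C)(C(C)C)C(C)C)cc(C)c3O2)O | intermediate
12 | (2R,4Z)-1-chloro-7-{(2R)-2,8-dimethyl-6-[(triisopropylsilyl)oxy]-2H-chromen-2-yl}-4-(tributylstannyl)hept-4-en-2-ol | ClC[C@@H](C/C([Sn](CCCC)(CCCC)CCCC)=C/CC[C@]2(C)C=Cc3cc(O[Si](C(C)C)(C(C)C)C(C)C)cc(C)c3O2)O | intermediate
13 | (2R,4E)-1-chloro-7-{(2R)-2,8-dimethyl-6-[(triisopropylsilyl)oxy]-2H-chromen-2-yl}-4-methylhept-4-en-2-ol | ClC[C@@H](C/C(C)=C/CC[C@]2(C)C=Cc3cc(O[Si](C(C)C)(C(C)C)C(C)C)cc(C)c3O2)O | intermediate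
14 | (2R)-2-[(2E)-5-{(2R)-2,8-dimethyl-6-[(triisopropylsilyl)oxy]-2H-chromen-2-yl}-2-methylpent-2-en-1-yl]oxirane | C1[C@@H](C/C(C)=C/CC[C@]2(C)C=Cc3cc(O[Si](C(C)C)(C(C)C)C(C)C)cc(C)c3O2)O1 | intermediate (not isolated)
15 | (3R,5E)-8-{(2R)-2,8-dimethyl-6-[(triisopropylsilyl)oxy]-2H-chromen-2-yl}-5-methylocta-1,5-dien-3-ol | C=C[C@@H](C/C(C)=C/CC[C@]2(C)C=Cc3cc(O[Si](C(C)C)(C(C)C)C(C)C)cc(C)c3O2)O | intermediate
16 | triethyl phosphonoacetate | CCOC(=O)CP(=O)(OCC)OCC | starting material
17 | 5-bromo-2-methylpent-2-ene | CC(C)=CCCBr | starting material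
18 | ethyl 2-(diethoxyphosphoryl)-6-methylhept-5-enoate | CCOC(=O)C(CCC=C(C)C)P(=O)(OCC)OCC | intermediate
19 | ethyl 6-methyl-2-methylidenehept-5-enoate | CCOC(=O)C(=C)CCC=C(C)C | intermediate
20 | 6-methyl-2-methylidenehept-5-enoic acid | OC(=O)C(=C)CCC=C(C)C | intermediate
21 | (3R,5E)-8-{(2R)-2,8-dimethyl-6-[(triisopropylsilyl)oxy]-2H-chromen-2-yl}-5-methylocta-1,5-dien-3-yl 6-methyl-2-methylidenehept-5-enoate | C=C[C@@H](C/C(C)=C/CC[C@]2(C)C=Cc3cc(O[Si](C(C)C)(C(C)C)C(C)C)cc(C)c3O2)OC(=O)C(=C)CCC=C(C)C | intermediate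
22 | (5R)-5-[(2E)-5-{(2R)-2,8-dimethyl-6-[(triisopropylsilyl)oxy]-2H-chromen-2-yl}-2-methylpent-2-en-1-yl]-3-(4-methylpent-3-en-1-yl)furan-2(5H)-one | CC(C)=CCCC1=C[C@@H](C/C(C)=C/CC[C@]2(C)C=Cc3cc(O[Si](C(C)C)(C(C)C)C(C)C)cc(C)c3O2)OC1=O | intermediate
23 | 2'-epi-tuberatolide B | CC(C)=CCCC1=C[C@@H](C/C(C)=C/CC[C@]2(C)C=Cc3cc(O)cc(C)c3O2)OC1=O | target

**Step count**

Total: 14 steps. Longest linear sequence: 11 steps (steps 1–8 and 12–14); steps 9–11 make the acid 20 in a side branch.

**Steps most likely to fail, with fallbacks**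

1. Step 4 (Proposed new method). What may go wrong:
- insufficient facial discrimination between CH3 and the CH2CH2 chain inside the ion pair;
- head-to-tail self-condensation of the enol ether;
- heterolysis of the O1–C2 bond at the β-aryloxy aldehyde stage (retro-oxa-Michael) followed by unselective recombination;
- acid-induced ionisation of the product at C2–O1.

Fallback by known chemistry, setting out from 2 and 3 and returning at 9: acid 3 is treated with methyllithium (2 equiv) to give 6-(trimethylsilyl)hex-5-yn-2-one F1. Ethynylmagnesium bromide converts it into racemic 3-methyl-7-(trimethylsilyl)hepta-1,6-diyn-3-ol F2. Its trifluoroacetate, formed in situ (trifluoroacetic anhydride, DBU), etherifies phenol 2 under CuCl2·2H2O catalysis to the racemic aryl propargyl ether triisopropyl(3-methyl-4-{[3-methyl-7-(trimethylsilyl)hepta-1,6-diyn-3-yl]oxy}phenoxy)silane F3. Heating in N,N-diethylaniline (propargyl Claisen rearrangement, 1,5-hydrogen shift, oxa-6π electrocyclisation) should give the racemic chromene F4. Preparative chromatography on a chiral stationary phase would then deliver 9 and remove its (S)-enantiomer F5.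

2. Step 6 (with step 7 depending on it). What may go wrong: loss of regiocontrol in tin delivery by the homopropargylic hydroxyl group (distal stannane), or protodestannylation competing with methyl transfer in the next step.

Fallback, setting out from 9 and returning at 13, which builds the alkene by syn-hydrometalation of a methyl alkyne instead: 9 is desilylated with MeLi·LiBr and the acetylide is quenched with iodomethane to give the methyl alkyne {[(2R)-2,8-dimethyl-2-(pent-3-yn-1-yl)-2H-chromen-6-yl]oxy}triisopropylsilane F6. Hydrozirconation with Cp2Zr(H)Cl (syn addition, zirconium at the methyl-bearing carbon) and iodinolysis should give the (E)-alkenyl iodide {[(2R)-2-[(3E)-4-iodopent-3-en-1-yl]-2,8-dimethyl-2H-chromen-6-yl]oxy}triisopropylsilane F7. Iodine–lithium exchange (t-BuLi), transmetalation with MgBr2·OEt2 and CuI-catalysed opening of 10 at its CH2 carbon would give 13.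

3. Step 3. What may go wrong: the titanium methylidene engaging the alkyne (titanacyclobutene formation), or hydrolysis of the acid-labile enol ether during isolation.

Fallback, setting out from 2 and returning at 5, which makes the aryl–O–vinyl bond by cross-coupling instead of carbonyl methylenation: 2,3-dibromopropene is alkylated with lithiated 1-(trimethylsilyl)propyne to give 2-bromo-6-(trimethylsilyl)hex-1-en-5-yne F8. Ullmann-type C–O coupling of F8 with phenol 2 (CuI, N,N-dimethylglycine, Cs2CO3, dioxane, 90 °C) should give 5.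

**Further compounds**

F1 | step 4 | 6-(trimethylsilyl)hex-5-yn-2-one | CC(=O)CCC#C[Si](C)(C)C
F2 | step 4 | 3-methyl-7-(trimethylsilyl)hepta-1,6-diyn-3-ol (racemic) | CC(O)(C#C)CCC#C[Si](C)(C)C
F3 | step 4 | triisopropyl(3-methyl-4-{[3-methyl-7-(trimethylsilyl)hepta-1,6-diyn-3-yl]oxy}phenoxy)silane (racemic) | C#CC(C)(CCC#C[Si](C)(C)C)Oc1ccc(O[Si](C(C)C)(C(C)C)C(C)C)cc1C
F4 | step 4 | racemic {[2,8-dimethyl-2-[4-(trimethylsilyl)but-3-yn-1-yl]-2H-chromen-6-yl]oxy}triisopropylsilane | C[Si](C)(C)C#CCCC1(C)C=Cc2cc(O[Si](C(C)C)(C(C)C)C(C)C)cc(C)c2O1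
F5 | step 4 | {[(2S)-2,8-dimethyl-2-[4-(trimethylsilyl)but-3-yn-1-yl]-2H-chromen-6-yl]oxy}triisopropylsilane | C[Si](C)(C)C#CCC[C@@]1(C)C=Cc2cc(O[Si](C(C)C)(C(C)C)C(C)C)cc(C)c2O1
F6 | step 6 | {[(2R)-2,8-dimethyl-2-(pent-3-yn-1-yl)-2H-chromen-6-yl]oxy}triisopropylsilane | CC#CCC[C@]1(C)C=Cc2cc(O[Si](C(C)C)(C(C)C)C(C)C)cc(C)c2O1
F7 | step 6 | {[(2R)-2-[(3E)-4-iodopent-3-en-1-yl]-2,8-dimethyl-2H-chromen-6-yl]oxy}triisopropylsilane | I/C(C)=C/CC[C@]1(C)C=Cc2cc(O[Si](C(C)C)(C(C)C)C(C)C)cc(C)c2O1
F8 | step 3 | 2-bromo-6-(trimethylsilyl)hex-1-en-5-yne | C=C(Br)CCC#C[Si](C)(C)C
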